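Readings and results stem from a simulated flask for substances that don't exist, noise included.

The ash run is the very flask asked about, followed as far as 5.00 d, and I read it to learn what to watch up to 15 d.

- ash: starting material 10 mM; second substrate 10 mM; precatalyst 2 µM; the very flask that is asked about, followed so far
- flask: starting material 10 mM; second substrate 10.0 mM; precatalyst 2.0 µM; time 15 d

ash run (percent of the starting material charged)

| time / d | target / % | starting material / % |
|---|---|---|
| 1.04 | 67 | 35 |
| 2.50 | 99 | 0 |
| 3.00 | 103 | 0 |
| 5.00 | 99 | 0 |

(readings scatter by 2 percentage points)

- the reaction counts as stopped when no species that holds the starting material changes by six tenths of a point or more over the second half of the time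

- which holds at 15 d: what has brought the reaction to rest, or that it has not come to rest (forward and back rates have come level / all of the starting material has reacted / it is still moving / no working catalyst is left)
- amount of target at 15 d, in percent of the starting material charged

1. At 1.04 d the ash run shows 35% of the starting material left. Taking its loss as first order, I get 0.687 d. This is the read halving time: the time a first-order loss needs to halve what is there.

2. The target gives a second way. Its 67% at that time leaves 33.0% unconverted, which gives 0.650 d. The two left-over figures differ by 2 percentage points, the scatter of a reading, and they come from different species, so I trust the reading.

3. The first-order law and the readings part at 2.50 d. The law leaves 8.02%, more than the 0% read. The law is the one that cheats: the tail in the readings falls faster, so for that tail my halving time errs on the long side. The part to watch in this flask lies before 2.50 d.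

4. I reckon only the correction to a full yield. In this flask 15 d holds 21.8 halving times, which by that law, as my estimate, leaves <0.001% of the starting material. The late target readings average 100% with no trend, so I commit to that yield.

5. The forecast holds that all of the starting material has reacted and puts the target at 100%: “with the reaction stopped because the starting material is used up”.

6. The flask gives 100% of target at 15 d, and all of the starting material has reacted, with 0% of it left.

    starting material + enzyme ⇌ complex A (K = 80.8 M⁻¹, k = 1.94 × 10⁶ M⁻¹ h⁻¹)
    complex A → enzyme + target (k = 5130 h⁻¹)
    second substrate + enzyme ⇌ complex B (K = 3900 M⁻¹, k = 4.69 × 10⁵ M⁻¹ h⁻¹)
    complex B → enzyme + second product (k = 134 h⁻¹)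
    precatalyst → enzyme (k = 0.534 h⁻¹)

In this flask the making of target from complex A passes the midpoint of its turnover at 0.754 d, far earlier than 15 d, which spans 21.8 read halving times of 0.687 d. The neighbour flask holds 25 mM of second substrate; stretching the halving time by that charge over 10.0 mM, as my own allowance, still fits 8.73 halving times into 15 d, and that neighbour ends with 0% of the starting material left and 100% of target.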